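**Strategy.** The 4-hydroxy-3-methylfuran-2(5H)-one ring is taken apart at O1–C5 and C2–C3: C2 with its two oxygens (O1 and the carbonyl oxygen) is carbon dioxide, and C3–C4–C5 with the exocyclic CH is an ethyl alkynyl ketone. In the last step ynone 17 is carboxylated at the ketone α-carbon, and the β-ketocarboxylate closes onto the silver-activated alkyne by 5-exo-dig O-attack. This gives the (Z)-ylidene tetronic acid directly, without protecting groups. The ynone comes from (R)-linalool (carbinol stereocentre, E-alkene), an (S)-3-methylpent-4-ynyl bromide made by asymmetric hydrogenation, 3-furylmethyl Grignard reagent and propanoyl chloride.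

Key step: step 12

Assumption: (R)-(−)-linalool of high enantiomeric purity and 3-(chloromethyl)furan are purchased; the two stereocentres are remote and are set independently of each other.

**Step 1**
Reactants: 1 3-methylideneoxolan-2-one (α-methylene-γ-butyrolactone)
Product: 2 (3S)-3-methyloxolan-2-one
Conditions: H2 (100 atm), Ru(OAc)2[(R)-BINAP] (0.5 mol %), CH2Cl2, 50 °C
Reagents that add atoms: none
Why: BINAP–ruthenium asymmetric hydrogenation (Noyori type) of the exocyclic conjugated C=C, in which the lactone carbonyl and the alkene chelate the metal so that the ligand alone selects the enantioface and sets the α-methyl stereocentre; the (R)-ligand is expected to give the (S)-lactone, the sense is to be confirmed on the first run and the antipodal ligand used otherwise.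

**Step 2**
Reactants: 2 (3S)-3-methyloxolan-2-one
Product: 3 (3S)-3-methyloxolan-2-ol (lactol, anomer mixture, used crude)
Conditions: i-Bu2AlH (1.05 equiv), CH2Cl2, −78 °C; aq. potassium sodium tartrate
Reagents that add atoms: none
Why: Low-temperature i-Bu2AlH half-reduction of a γ-lactone stops at the aluminium hemiacetal and should give the lactol without touching the α-stereocentre, since no base is present.

**Step 3**
Reactants: 3 (3S)-3-methyloxolan-2-ol
Product: 4 (3S)-1,1,5-tribromo-3-methylpent-1-ene
Conditions: CBr4 (3 equiv), PPh3 (6 equiv), 2,6-lutidine (1.5 equiv), CH2Cl2, 0 °C → rt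
Reagents that add atoms: carbon tetrabromide, BrC(Br)(Br)Br
Why: Corey–Fuchs (Ramirez) dibromo-olefination of the ring-opened hydroxy aldehyde under non-basic conditions should leave the α-stereocentre intact, and the Ph3PBr2 generated together with the ylide converts the released primary alcohol into the bromide (Appel-type substitution).

**Step 4**
Reactants: 4 (3S)-1,1,5-tribromo-3-methylpent-1-ene
Product: 5 (S)-(5-bromo-3-methylpent-1-yn-1-yl)trimethylsilane
Conditions: n-BuLi (2.1 equiv), THF, −78 °C; Me3SiCl (1.3 equiv), −78 → 0 °C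
Reagents that add atoms: chlorotrimethylsilane, C[Si](C)(C)Cl
Why: Second stage of the Corey–Fuchs sequence (Br/Li exchange, Fritsch–Buttenberg–Wiechell-type elimination, acetylide silylation); at −78 °C n-BuLi should exchange the vinylic bromine far faster than it attacks the primary alkyl bromide.

**Step 5**
Reactants: 6 (R)-(−)-linalool
Product: 7 (2E,6R)-2,6-dimethylocta-2,7-diene-1,6-diol
Conditions: SeO2 (0.3 equiv), t-BuOOH (2.5 equiv), salicylic acid (0.1 equiv), CH2Cl2, rt; then NaBH4, MeOH, 0 °C
Reagents that add atoms: selenium dioxide, O=[Se]=O (oxygen donor, re-oxidised by tert-butyl hydroperoxide, CC(C)(C)OO)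
Why: Sharpless SeO2/t-BuOOH allylic oxidation (ene reaction, then [2,3]-sigmatropic shift) attacks the (E)-methyl group of the only trisubstituted alkene and leaves the carbinol stereocentre untouched, while NaBH4 returns any over-oxidised enal to the allylic alcohol.

**Step 6**
Reactants: 7 (2E,6R)-2,6-dimethylocta-2,7-diene-1,6-diol
Product: 8 (3R,6E)-8-chloro-3,7-dimethylocta-1,6-dien-3-ol
Conditions: MsCl (1.1 equiv), 2,4,6-collidine, LiCl, DMF, 0 °C
Reagents that add atoms: lithium chloride, [Li+].[Cl-]
Why: Meyers–Collington chlorination, in which the primary allylic alcohol is mesylated in preference to the hindered tertiary one and displaced by chloride in an SN2 reaction without allylic transposition.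

**Step 7**
Reactants: 5 (S)-(5-bromo-3-methylpent-1-yn-1-yl)trimethylsilane; 8 (3R,6E)-8-chloro-3,7-dimethylocta-1,6-dien-3-ol
Product: 10 (3R,6E,11S)-3,7,11-trimethyl-13-(trimethylsilyl)trideca-1,6-dien-12-yn-3-ol, via alkylmagnesium bromide 9 (not isolated)
Conditions: 5, Mg, THF, rt; 8 (1.3 equiv), MeMgCl (1.3 equiv), THF, −40 °C; Li2CuCl4 (5 mol %), then 9 added slowly, −40 → 0 °C; aq. NH4Cl
Reagents that add atoms: none
Why: Copper-catalysed Grignard–allylic chloride cross-coupling (Kochi conditions), which with Li2CuCl4 in THF should substitute a primary (E)-2-methylallylic chloride at the α-carbon with retention of the E geometry, the tertiary hydroxyl being masked as its magnesium alkoxide by MeMgCl.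

**Step 8**
Reactants: 10 (3R,6E,11S)-3,7,11-trimethyl-13-(trimethylsilyl)trideca-1,6-dien-12-yn-3-ol
Product: 12 (3R,6E,11S)-3,7,11-trimethyltridec-6-en-12-yne-1,3-diol, via B-alkyl-9-BBN adduct 11 (not isolated)
Conditions: 9-BBN (2.2 equiv), THF, 0 °C → rt; then MeOH, 3 M NaOH, 30% H2O2, 0 °C → rt
Reagents that add atoms: hydrogen peroxide, OO
Why: Hydroboration–oxidation, in which 9-BBN adds anti-Markovnikov to the monosubstituted vinyl group much faster than to the trisubstituted alkene or the silylalkyne, and the alkaline peroxide/methanol work-up oxidises the C–B bond and removes the alkynyl silyl group in the same flask (protodesilylation).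

**Step 9**
Reactants: 12 (3R,6E,11S)-3,7,11-trimethyltridec-6-en-12-yne-1,3-diol
Product: 13 (3R,6E,11S)-3-hydroxy-3,7,11-trimethyltridec-6-en-12-yn-1-yl 4-methylbenzenesulfonate
Conditions: TsCl (1.2 equiv), pyridine, CH2Cl2, 0 °C
Reagents that add atoms: 4-methylbenzenesulfonyl chloride, Cc1ccc(cc1)S(Cl)(=O)=O
Why: Selective sulfonylation of the primary alcohol, the tertiary alcohol being too hindered to react with TsCl/pyridine.

**Step 10**
Reactants: 13 (3R,6E,11S)-3-hydroxy-3,7,11-trimethyltridec-6-en-12-yn-1-yl 4-methylbenzenesulfonate; 14 3-(chloromethyl)furan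
Product: 16 (4S,7E,12S)-1-(furan-3-yl)-4,8,12-trimethyltetradec-7-en-13-yn-4-ol, via furan-3-ylmethylmagnesium chloride 15 (not isolated)
Conditions: 14, Mg, THF, 0 °C (4 equiv of 15); 13, Li2CuCl4 (5 mol %), THF, −78 → 0 °C; aq. NH4Cl
Reagents that add atoms: none
Why: Copper-catalysed sp3–sp3 coupling of a primary tosylate with a Grignard reagent (Fouquet–Schlosser/Kochi type), in which 3-furylmethylmagnesium chloride should couple at its exocyclic carbon and the excess reagent serves as base for the O–H and the C≡C–H.

**Step 11**
Reactants: 16 (4S,7E,12S)-1-(furan-3-yl)-4,8,12-trimethyltetradec-7-en-13-yn-4-ol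
Product: 17 (6S,10E,14S)-17-(furan-3-yl)-14-hydroxy-6,10,14-trimethylheptadec-10-en-4-yn-3-one
Conditions: EtCOCl (1.3 equiv), PdCl2(PPh3)2 (2 mol %), CuI (4 mol %), Et3N (1.3 equiv), THF, rt
Reagents that add atoms: propanoyl chloride, CCC(Cl)=O
Why: Acyl Sonogashira coupling, in which the copper acetylide transmetalates to the acylpalladium chloride formed from the acid chloride, giving the ynone under mild amine conditions that the tertiary alcohol and the furan should tolerate.

**Step 12**
Reactants: 17 (6S,10E,14S)-17-(furan-3-yl)-14-hydroxy-6,10,14-trimethylheptadec-10-en-4-yn-3-one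
Product: 19 (5Z)-5-[(2S,6E,10S)-13-(furan-3-yl)-10-hydroxy-2,6,10-trimethyltridec-6-en-1-ylidene]-4-hydroxy-3-methylfuran-2(5H)-one (CNP0217216.2), via β-ketocarboxylate 18 (not isolated)
Conditions: CO2 (1.0 MPa), AgOAc (10 mol %), MTBD (2.5 equiv), MeCN, 25 °C; then 1 M HCl
Reagents that add atoms: carbon dioxide, O=C=O
Why: MTBD reversibly enolises the only enolisable α-position of 17 (the CH2 of the ethyl ketone, which becomes ring C3) and the enolate adds to CO2 at carbon to give β-ketocarboxylate 18, whose carboxylate oxygen attacks the alkyne carbon next to the ketone (ring C5), activated by monovalent silver, anti to the metal; protodeargentation and enolisation then give the tetronate, whose amidinium salt pulls both equilibria forward. The closest known reaction type is the silver-catalysed carboxylative cyclisation of alkynyl ketones and conjugated ynones with CO2 (enolate carboxylation followed by alkyne oxyfunctionalisation). The one ring is closed in the 5-exo-dig mode. No stereocentre is formed; the Z geometry of the exocyclic C5=CH bond should follow from anti oxyargentation and stereoretentive protonolysis of the vinylsilver, which puts the ring oxygen cis to the side chain. The step needs C- over O-carboxylation, 5-exo over 6-endo closure (which would lead to a 4-hydroxy-2-pyranone) and α′- over γ-deprotonation (which would erode the propargylic stereocentre); the first two are secured by the silver–alkyne activation and the short tether of 18, the third by the higher kinetic acidity of the unhindered α′-CH2 and by fast, irreversible ring closure at room temperature. The tertiary alcohol, the furan and the trisubstituted alkene should be inert to AgOAc, amidine and CO2.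

**Compound list**
1 | 3-methylideneoxolan-2-one (α-methylene-γ-butyrolactone) | C=C1CCOC1=O | starting material
2 | (3S)-3-methyloxolan-2-one | C[C@H]1CCOC1=O | intermediate
3 | (3S)-3-methyloxolan-2-ol (anomer mixture) | C[C@H]1CCOC1O | intermediate
4 | (3S)-1,1,5-tribromo-3-methylpent-1-ene | BrCC[C@H](C)C=C(Br)Br | intermediate
5 | (S)-(5-bromo-3-methylpent-1-yn-1-yl)trimethylsilane | C[Si](C)(C)C#C[C@@H](C)CCBr | intermediate
6 | (R)-(−)-linalool, (3R)-3,7-dimethylocta-1,6-dien-3-ol | C=C[C@](C)(O)CCC=C(C)C | starting material
7 | (2E,6R)-2,6-dimethylocta-2,7-diene-1,6-diol | C=C[C@](C)(O)CC/C=C(\C)CO | intermediate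
8 | (3R,6E)-8-chloro-3,7-dimethylocta-1,6-dien-3-ol | C=C[C@](C)(O)CC/C=C(\C)CCl | intermediate
9 | [(3S)-3-methyl-5-(trimethylsilyl)pent-4-yn-1-yl]magnesium bromide | C[Si](C)(C)C#C[C@@H](C)CC[Mg]Br | intermediate
10 | (3R,6E,11S)-3,7,11-trimethyl-13-(trimethylsilyl)trideca-1,6-dien-12-yn-3-ol | C=C[C@](C)(O)CC/C=C(\C)CCC[C@H](C)C#C[Si](C)(C)C | intermediate
11 | B-alkyl-9-BBN adduct of 10 (boron on the former vinyl terminus) | C1CCC2CCCC1B2CC[C@](C)(O)CC/C=C(\C)CCC[C@H](C)C#C[Si](C)(C)C | intermediate
12 | (3R,6E,11S)-3,7,11-trimethyltridec-6-en-12-yne-1,3-diol | OCC[C@](C)(O)CC/C=C(\C)CCC[C@H](C)C#C | intermediate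
13 | (3R,6E,11S)-3-hydroxy-3,7,11-trimethyltridec-6-en-12-yn-1-yl 4-methylbenzenesulfonate | Cc1ccc(cc1)S(=O)(=O)OCC[C@](C)(O)CC/C=C(\C)CCC[C@H](C)C#C | intermediate
14 | 3-(chloromethyl)furan | ClCc1ccoc1 | starting material
15 | furan-3-ylmethylmagnesium chloride | Cl[Mg]Cc1ccoc1 | intermediate
16 | (4S,7E,12S)-1-(furan-3-yl)-4,8,12-trimethyltetradec-7-en-13-yn-4-ol | C#C[C@@H](C)CCC/C(C)=C/CC[C@@](C)(O)CCCc1ccoc1 | intermediate
17 | (6S,10E,14S)-17-(furan-3-yl)-14-hydroxy-6,10,14-trimethylheptadec-10-en-4-yn-3-one | CCC(=O)C#C[C@@H](C)CCC/C(C)=C/CC[C@@](C)(O)CCCc1ccoc1 | intermediate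
18 | (6S,10E,14S)-17-(furan-3-yl)-14-hydroxy-2,6,10,14-tetramethyl-3-oxoheptadec-10-en-4-ynoic acid (formed as its MTBD-H carboxylate, C2 epimers) | OC(=O)C(C)C(=O)C#C[C@@H](C)CCC/C(C)=C/CC[C@@](C)(O)CCCc1ccoc1 | intermediate
19 | (5Z)-5-[(2S,6E,10S)-13-(furan-3-yl)-10-hydroxy-2,6,10-trimethyltridec-6-en-1-ylidene]-4-hydroxy-3-methylfuran-2(5H)-one | CC1=C(O)/C(=C/[C@@H](C)CCC/C(C)=C/CC[C@@](C)(O)CCCc2ccoc2)OC1=O | target

**Step count and risks**
Total steps: 12. Longest linear sequence: 10 steps (1–4, then 7–12); the linalool branch (5, 6) joins at step 7.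

Steps most likely to fail:

1. Step 12. The propargylic stereocentre may erode through γ-deprotonation and ynone–allenone equilibration under the amidine, CO2 capture may be incomplete, or closure may leak to the 6-endo mode. Fallback, setting out from 17 and coming back at 19: carboxylation is uncoupled from ring closure and run under kinetic control. Ynone 17 is enolised with LiN(SiMe3)2 (2.1 equiv, THF, −78 °C) and the lithium enolate is quenched with CO2 gas to give lithium (6S,10E,14S)-17-(furan-3-yl)-14-hydroxy-2,6,10,14-tetramethyl-3-oxoheptadec-10-en-4-ynoate F1. After exchange of THF for MeCN in the cold, AgOAc (10 mol %) with AcOH (1 equiv) should effect the same 5-exo-dig O–C5 closure without any equilibrating base.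

2. Step 7. Substitution may leak to SN2′ attack at the γ-carbon, the E geometry may scramble through the allylcopper intermediate, and the Grignard reagent may homocouple. Fallback, setting out from 7 (with 5) and coming back at 10: the primary allylic alcohol of 7 is acetylated selectively (Ac2O, pyridine, 0 °C) to (2E,6R)-6-hydroxy-2,6-dimethylocta-2,7-dien-1-yl acetate F2. This is joined to bromide 5 by nickel-catalysed reductive cross-electrophile coupling (NiCl2(dme), 4,4′,4″-tri-tert-butyl-2,2′:6′,2″-terpyridine, Zn, THF/DMA, 40 °C), which favours the linear E product and needs no Grignard reagent.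

3. Step 10. The sp3–sp3 substitution may be slow, which allows intramolecular oxetane closure by the γ-alkoxide and dimerisation of the furylmethyl Grignard reagent. Fallback, setting out from 13 (with 14) and coming back at 16: 14 is converted with PhSO2Na (DMF, rt) into 3-[(phenylsulfonyl)methyl]furan F3. Its lithio derivative (n-BuLi, THF, −78 °C; 2.2 equiv of F3) alkylates tosylate 13 to (4R,7E,12S)-1-(furan-3-yl)-4,8,12-trimethyl-1-(phenylsulfonyl)tetradec-7-en-13-yn-4-ol F4 (C1 epimers). Reductive desulfonylation (Mg, MeOH, rt) then gives 16.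

**Further compounds**
F1 | step 12 | lithium (6S,10E,14S)-17-(furan-3-yl)-14-hydroxy-2,6,10,14-tetramethyl-3-oxoheptadec-10-en-4-ynoate | [Li+].[O-]C(=O)C(C)C(=O)C#C[C@@H](C)CCC/C(C)=C/CC[C@@](C)(O)CCCc1ccoc1
F2 | step 7 | (2E,6R)-6-hydroxy-2,6-dimethylocta-2,7-dien-1-yl acetate | C=C[C@](C)(O)CC/C=C(\C)COC(C)=O
F3 | step 10 | 3-[(phenylsulfonyl)methyl]furan | O=S(=O)(Cc1ccoc1)c1ccccc1
F4 | step 10 | (4R,7E,12S)-1-(furan-3-yl)-4,8,12-trimethyl-1-(phenylsulfonyl)tetradec-7-en-13-yn-4-ol | C#C[C@@H](C)CCC/C(C)=C/CC[C@@](C)(O)CCC(c1ccoc1)S(=O)(=O)c1ccccc1
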